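The target is a pyrrole-2-carboxylate whose ring carbon C3 carries an unbranched, unfunctionalised C23 chain. Everything rests on cutting this chain at the CH2–CH2 bond between the ninth and tenth carbon counted from the terminal methyl (C14–C15 counted from the pyrrole ring): it is remote from the ring, the N–H and the ester, so it can be forged directly as an sp3–sp3 bond that leaves no functional trace. In one operation the key step hydroborates the terminal alkene of a 3-(tetradec-13-enyl)pyrrole ester and couples the primary borane with 1-bromononane (alkyl–alkyl Suzuki–Miyaura), giving the target itself. That alkene precursor comes in one step from a 3-bromopyrrole ester and a symmetrical C14 diene.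

Key step: step 2

Remark on the chemistry: the target has no stereocentre, so no stereocontrol is needed; compounds 1, 2 and 5 and 9-BBN are taken as catalogue chemicals.

Step 1
Reactants: 1 tetradeca-1,13-diene; 2 methyl 3-bromo-1H-pyrrole-2-carboxylate
Product: 4 methyl 3-(tetradec-13-en-1-yl)-1H-pyrrole-2-carboxylate, via B-(tetradec-13-enyl)-9-BBN 3 (not isolated)
Conditions: 1 (6 equiv), 9-BBN (1.5 equiv), THF, 0 °C to rt; then 2 (1 equiv), Pd(OAc)2 (5 mol%), SPhos (10 mol%), 3 M aq. K3PO4 (3 equiv), THF, 65 °C
Reagents that add atoms: none
Why: Anti-Markovnikov hydroboration of one terminal C=C of the excess diene gives a primary B-alkyl-9-BBN that should transfer only its primary alkyl group to the C3–Br bond of 2 in a B-alkyl Suzuki–Miyaura coupling, the electron-rich SPhos ligand serving the electron-rich N–H bromopyrrole, while the second alkene and the ester stay inert and the excess of 1 keeps double hydroboration statistically minor.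

Step 2
Reactants: 4 methyl 3-(tetradec-13-en-1-yl)-1H-pyrrole-2-carboxylate; 5 1-bromononane
Product: 7 methyl 3-tricosyl-1H-pyrrole-2-carboxylate, via pyrrolyl-tetradecyl-9-BBN 6 (not isolated)
Conditions: 9-BBN (1.2 equiv), THF, 0 °C to rt; then 5 (1.5 equiv), Pd(OAc)2 (4 mol%), PCy3 (8 mol%), K3PO4·H2O (1.5 equiv), THF, rt
Reagents that add atoms: none
Why: 9-BBN adds anti-Markovnikov to the terminal C=C of 4 to give the primary borane 6, Pd(0)/PCy3 then inserts into the C–Br bond of 5 by an SN2-type oxidative addition, the base-activated borate transfers its primary alkyl group to palladium, and reductive elimination forms the CH2–CH2 bond. The closest known reaction type is the room-temperature alkyl–alkyl (B-alkyl) Suzuki–Miyaura coupling of primary alkyl bromides bearing β-hydrogens with B-alkyl-9-BBN reagents. No ring is closed and no stereocentre is created, so the step needs only chemoselectivity. The hydroboration should spare the ester (9-BBN reduces esters very slowly at rt) and the N–H (the pyrrole nitrogen lone pair belongs to the aromatic sextet and cannot coordinate boron, and any N–B bond would be hydrolysed by the hydrated base). The bulky, electron-rich PCy3 should let transmetalation and reductive elimination outrun β-hydride elimination from the nonyl–palladium intermediate, and only the primary B–C bond of 6 is transferred because the secondary bicyclic B–C bonds transmetalate far more slowly. N-Alkylation of the pyrrole by 5 should not compete with the weak, sparingly soluble K3PO4·H2O at room temperature, and the excess of cheap 5 leaves with the non-polar fraction.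

Compound list
1 | tetradeca-1,13-diene | C=CCCCCCCCCCCC=C | starting material
2 | methyl 3-bromo-1H-pyrrole-2-carboxylate | COC(=O)c1[nH]ccc1Br | starting material
3 | 9-(tetradec-13-en-1-yl)-9-borabicyclo[3.3.1]nonane | C=CCCCCCCCCCCCCB1C2CCCC1CCC2 | intermediate
4 | methyl 3-(tetradec-13-en-1-yl)-1H-pyrrole-2-carboxylate | C=CCCCCCCCCCCCCc1cc[nH]c1C(=O)OC | intermediate
5 | 1-bromononane | CCCCCCCCCBr | starting material
6 | methyl 3-[14-(9-borabicyclo[3.3.1]nonan-9-yl)tetradecyl]-1H-pyrrole-2-carboxylate | COC(=O)c1[nH]ccc1CCCCCCCCCCCCCCB1C2CCCC1CCC2 | intermediate
7 | methyl 3-tricosyl-1H-pyrrole-2-carboxylate | CCCCCCCCCCCCCCCCCCCCCCCc1cc[nH]c1C(=O)OC | target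

Total step count: 2
Longest linear sequence: 2 steps (1 → 4 → 7)

Steps most likely to fail (the route has only two steps, so both are ranked and there is no third):

Step 1. What may go wrong: oxidative addition into the electron-rich, partly deprotonated N–H bromopyrrole may be slow, so that protodebromination of 2 and protodeboronation of 3 take over. Double hydroboration of the diene may also divert material into a bis-pyrrole. Fallback (sets out from 1, comes back at 4): the pyrrole ring is built onto the chain instead of the chain being coupled to a preformed ring. Mono-hydroboration of excess 1 with 9-BBN gives 3 as before. Oxidation of 3 (NaOH, H2O2, THF, 0 °C) gives tetradec-13-en-1-ol F1. Tosylation (TsCl, pyridine, CH2Cl2, 0 °C) gives tetradec-13-en-1-yl 4-methylbenzenesulfonate F2. Displacement with lithium acetylide–ethylenediamine complex (DMSO, rt) gives hexadec-15-en-1-yne F3. Silver-catalysed isocyanide–alkyne cycloaddition of F3 with methyl isocyanoacetate (Ag2CO3 10 mol%, NMP, 80 °C) should place the ester carbon next to the substituted alkyne carbon and so give 4, with the chain on C3 and the terminal alkene untouched.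

Step 2. What may go wrong: β-hydride elimination from the nonyl–palladium intermediate may outrun transmetalation, returning nonenes and protodeboronated material. Partial consumption of 9-BBN by the N–H may leave hydroboration incomplete. Base-promoted N-alkylation by the bromide may compete. Fallback (sets out from 4 and 5, comes back at 7): the same CH2–CH2 bond is formed with the roles of the partners exchanged and zinc in place of boron. Hydroboration of 4 with 9-BBN gives 6 as before. Oxidation of 6 with sodium perborate (THF/H2O, rt, mild enough for the methyl ester) gives methyl 3-(14-hydroxytetradecyl)-1H-pyrrole-2-carboxylate F4. Appel bromination (CBr4, PPh3, CH2Cl2, 0 °C) gives methyl 3-(14-bromotetradecyl)-1H-pyrrole-2-carboxylate F5. Separately, 5 is converted with zinc dust (cat. I2, DMA, 80 °C) into nonylzinc bromide F6, a reagent that tolerates the ester and the N–H. Alkyl–alkyl Negishi coupling of F5 with F6 (Pd2(dba)3, PCyp3, N-methylimidazole, THF/NMP, 80 °C) should give 7.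

Further compounds
F1 | step 1 | tetradec-13-en-1-ol | C=CCCCCCCCCCCCCO
F2 | step 1 | tetradec-13-en-1-yl 4-methylbenzenesulfonate | C=CCCCCCCCCCCCCOS(=O)(=O)c1ccc(C)cc1
F3 | step 1 | hexadec-15-en-1-yne | C=CCCCCCCCCCCCCC#C
F4 | step 2 | methyl 3-(14-hydroxytetradecyl)-1H-pyrrole-2-carboxylate | COC(=O)c1[nH]ccc1CCCCCCCCCCCCCCO
F5 | step 2 | methyl 3-(14-bromotetradecyl)-1H-pyrrole-2-carboxylate | COC(=O)c1[nH]ccc1CCCCCCCCCCCCCCBr
F6 | step 2 | nonylzinc bromide | CCCCCCCCC[Zn]Br
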